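## Structural features

The target is a C25 terpenoid made of a cis-fused decalin and a polyene side chain. Ring A (C1–C5, C10) is saturated and carries a gem-dimethyl group at C4; ring B (C5–C10) holds a tetrasubstituted C8=C9 olefin with a methyl on C8, and C10 bears the angular methyl. C9 carries the chain C11–C16, which ends on C17 of a furan-2(5H)-one (C17–C20, carbonyl C19); C11 and C12 are methylenes, C13 carries CH2OH, and C13=C14 (E, C12 cis to C15) and C15=C16 (E) are conjugated with the butenolide. There are only two stereocentres, C5 (R) and C10 (S); they are adjacent, C10 is quaternary, and the C5 hydrogen and the C10 methyl are cis, so both must be set together and early. The trienyl butenolide is sensitive to base (acidic C20 methylene), light and acid, and the primary allylic alcohol must not be ionised or oxidised, so the chain has to be attached last to a finished decalin. The real difficulties are the absolute cis ring fusion at a quaternary carbon next to the C4 gem-dimethyl group, the position of the tetrasubstituted olefin, and the geometry of the trisubstituted C13=C14 olefin. The key step exploits ring B: C7, C8, C9, C10 and C5 form a vinylcyclopropane when C5 and C9 are bonded (cyclopropane C5–C9–C10 fused to ring A, isopropenyl group = C7, C8 and the C8 methyl), and C6, the only ring B carbon without a substituent, is then one molecule of CO. C11 on C9 can be a carbonyl tied as a lactone to an oxygen on C1, which delivers the cyclopropane to one face of ring A and so sets C5 and C10.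

## Logic of the disconnections

The O–Si bond of 29 is the last bond formed before 30; the C13 hydroxymethyl group stays silylated so that C15 can be oxidised alone. The C15=C16 double bond of 29 is cut to 25 (C15 as aldehyde) and 27 (C16 as phosphonium carbon, made from 26). The cut puts the base-sensitive butenolide into the final C–C bond formation. The forward step must give the E olefin and must not disturb C13=C14.

The C12–C13 single bond of 24 (and so of 25) is cut to 18 (C12 as the terminal carbon of a vinyl group, to become a primary borane) and 22 (C13 as alkenyl iodide). The reason is that the C13=C14 geometry can then be fixed in a small fragment, 22, by a directed trans-hydroalumination of 20 (from 19), and only has to be retained in the coupling. The demand is a hydroboration that touches only the vinyl group of 18 and a coupling with retention at C13.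

The C11=C12 bond of 18 is cut to 17 (C11 aldehyde), and 17 goes back to 16 by adjustment of the oxidation level. This reduces the problem to a bicyclic allylic alcohol with no chain. The demand is methylenation of a hindered, tetrasubstituted enal.

The C1–H and C6–H bonds of 15 (the silyl ether of 16) are traced back to C–O bonds in 14, 12 and 11, and 11 to the ketone and lactone of 10. These oxygens are the price of the tether and of the CO unit. The forward step has to remove both without touching C8=C9. The C1 radical is a 2,2-disubstituted homoallyl radical and must be trapped faster than it can add to C9. The C6 radical has no comparable escape.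

The C5–C6 and C6–C7 bonds of 10 are cut, C6 leaves as 9 and the C5–C9 bond is restored, which gives 8. This removes ring B and replaces it by a cyclopropane whose configuration is dictated by a tether. The demand is insertion into C5–C9 and not C9–C10, with retention at C5. The olefin stays at C8=C9 because there it is tetrasubstituted and conjugated with the lactone carbonyl. The C7 methylene of 10, between ketone and enoate, is acidic, so the next step must reduce the ketone first and without base.

The C8=C7 double bond of 8 is cut to the C8 ketone of 7. The vinylcyclopropane is thus made only after the hot cyclopropanation step. The demand is methylenation of a ketone on a quaternary cyclopropane carbon in the presence of the lactone.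

The C9–C5 and C9–C10 bonds of 7 are cut to the diazo carbon and the C5=C10 olefin of 6. 6 goes back to 5 by diazo transfer, 5 to 2 and 3 (through 4), and 2 to 1. All three ring stereocentres of 7 then derive from the single carbinol of 2. The demand is that the carbenoid add to a trisubstituted olefin next to the gem-dimethyl carbon, which the five-membered tether makes possible on one face only. In 8 and 10 the C1 oxygen and C9 lie on the face opposite to the C5 hydrogen and the C10 methyl, and this corresponds to (5R,10S) in 30. It requires (S)-2 and therefore the (R)-oxazaborolidine.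

## Other disconnections considered

Alternative 1: The cut goes through C4–C5 and C9–C10, opening both rings to the acyclic (Z)-olefinic epoxy keto ester A2. In the forward sense a Lewis acid would open the (S)-epoxide at C4, C5 would attack, and the keto ester carbon C9 would close ring B onto C10 to give A1.
- In favour: two rings, two C–C bonds and both ring-fusion centres would arise in one operation, without a noble metal or CO. The C8 enol oxygen is the handle for the C8 methyl (sulfonylation, methyl cross-coupling) and the ester carbon is C11, so the sequence would meet the chosen route at 16 after removal of the C3 hydroxyl. That hydroxyl gives an ordinary secondary radical. On this point the alternative is better than the chosen plan, which has to delete two ring oxygens, one of them next to C10.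
- Against: the cis fusion rests on the Z olefin passing on its geometry in a concerted anti addition. With a tertiary cation at C10 and a weakly nucleophilic keto ester, closure of ring B could become stepwise, and trans-fused, monocyclic and oxygen-trapped products would be expected beside A1. A2 also needs an enantioselective epoxidation that tells two trisubstituted olefins apart.
- Comparison: in step count to 16 the alternative is about equal, perhaps slightly shorter. In stereochemical security the chosen plan is stronger, because the cyclopropane fixes the cis relation by geometry and not by the timing of a cation. The chain problem after 16 is the same for both.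

Alternative 2: The cut is C1–C10, with the C3–C8 bond reinstated: A3 goes back to the bicyclo[2.2.2]octenol A4, whose potassium alkoxide would undergo the anionic oxy-Cope shift.
- In favour: the sigmatropic shift inside the bicycle can only give the cis fusion, which makes it the equal of the chosen plan in stereospecificity. The C8=C9 olefin would appear in place without isomers, and A3 already carries C11 and C12 with an oxygen on C12. Only the C3 ketone would have to go, by an ionic Wolff–Kishner reduction. After the key step this alternative is clearly better: no deoxygenation at C1 and C6, no one-carbon homologation, and entry into the chosen route at the level of F9.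
- Against: A4 is a crowded bicycle with a bridgehead methyl, a tetrasubstituted olefin bearing two different groups, a gem-dimethyl carbon next to the carbinol and three stereocentres. Its enantioselective assembly would be long, and the facial selectivity of the vinyl addition to a neopentyl ketone is open. The rearrangement has to bond to a fully substituted olefin carbon, which would slow it and leave room for fragmentation of the alkoxide.
- Comparison: the mechanism is as clean as that of the chosen key step. Step economy is better after and worse before the key step. The balance is judged less favourable because every stereocentre of A4 needs external control, whereas here one catalytic reduction sets everything.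

Alternative 3: The cut is C9–C10 (ring B), leading from A5 back to the 1,7-enyne A6 and to (R)-α-ionone A7. Forward, a divalent palladium carboxylate catalyst with a phosphine would hydropalladate the alkyne, the C9 alkenylpalladium would add 6-exo to C10 of the ring olefin, and β-hydride loss would give C1=C2.
- In favour: A7 supplies ring A, the gem-dimethyl group and C5, and A6 is only a few steps away. C5 steers the insertion through the tether, so the cis fusion is as well secured as here (equal). C11, C12 and the C12 oxygen are in place and no ring oxygen has to be deleted. On paper it is the shortest of all the plans, and in step economy it is better than the chosen one.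
- Against: enantiopure A7 is not a bulk chemical and would need a resolution. The insertion has to engage a trisubstituted ring olefin to make a quaternary carbon, the least reactive olefin class for this process, where alkyne oligomerisation and hydride loss in other directions compete. A5 still needs a selective hydrogenation of C1=C2 and a reductive 1,3-transposition of the tertiary allylic alcohol (oxygen off C8, hydrogen onto C11, olefin into C8=C9) that must not ionise the allylic C12–O bond.
- Comparison: both key steps are metal insertions steered by a tether. The alternative is shorter but has two unsecured operations. The chosen plan is longer but each of its steps has close precedent.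

Key step: step 6

Remark: 1 and 26 are taken as catalogue compounds (1 is otherwise one Robinson annulation from isobutyraldehyde and ethyl vinyl ketone, 26 two steps from ethyl 3-methylbut-2-enoate by double allylic bromination and lactonisation); the C6 carbinol of 11 to 14 may be either epimer because that centre is removed in step 10.

## Steps

Step 1
Reactants: 1 2,4,4-trimethylcyclohex-2-en-1-one
Product: 2 (S)-2,4,4-trimethylcyclohex-2-en-1-ol
Conditions: (R)-2-methyl-CBS-oxazaborolidine (10 mol %), BH3·SMe2, THF, −20 °C
Reagents that add atoms: none
Why: Corey–Bakshi–Shibata reduction; the methyl-substituted olefinic carbon acts as the large group and the ring CH2 as the small one, so the (R)-catalyst should deliver hydride to give the (S)-carbinol (C1), the only stereocentre that is introduced by a reagent.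

Step 2
Reactants: 2 (S)-2,4,4-trimethylcyclohex-2-en-1-ol; 3 2,2,6-trimethyl-4H-1,3-dioxin-4-one
Product: 5 (S)-2,4,4-trimethylcyclohex-2-en-1-yl 3-oxobutanoate, via acetylketene 4 (not isolated)
Conditions: xylenes, 135 °C, acetone distilled off
Reagents that add atoms: none
Why: Thermal retro-[4+2] of the dioxinone releases acetylketene, which the alcohol traps (acetoacetylation) under neutral conditions; the C1–O bond is not touched, so the configuration is kept.

Step 3
Reactants: 5 (S)-2,4,4-trimethylcyclohex-2-en-1-yl 3-oxobutanoate
Product: 6 (S)-2,4,4-trimethylcyclohex-2-en-1-yl 2-diazo-3-oxobutanoate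
Conditions: p-ABSA, Et3N, MeCN, 0 °C → rt
Reagents that add atoms: 4-acetamidobenzenesulfonyl azide, CC(=O)Nc1ccc(cc1)S(=O)(=O)N=[N+]=[N-]
Why: Regitz diazo transfer to the active methylene of a β-keto ester; nothing else in the molecule is acidic enough to react.

Step 4
Reactants: 6 (S)-2,4,4-trimethylcyclohex-2-en-1-yl 2-diazo-3-oxobutanoate
Product: 7 acetyl cyclopropane lactone (cyclopropane C5–C9–C10 fused to ring A; lactone C9–C11(=O)–O–C1; acetyl on C9)
Conditions: Cu(acac)2 (5 mol %), toluene, 110 °C, slow addition
Reagents that add atoms: none
Why: Intramolecular cyclopropanation of the C5=C10 olefin by a copper carbenoid; the five-membered lactone tether can close only on the face of the C1 oxygen, so C5, C9 and C10 are set from C1 (C9 and the lactone oxygen on one face, C5–H and C10–CH3 on the other).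

Step 5
Reactants: 7 acetyl cyclopropane lactone
Product: 8 isopropenyl cyclopropane lactone (7 with C(CH3)=CH2 on C9)
Conditions: Ph3PCH3Br, KOtBu, THF, 0 → 45 °C
Reagents that add atoms: methyltriphenylphosphonium bromide, C[P+](c1ccccc1)(c1ccccc1)c1ccccc1.[Br-]
Why: Wittig methylenation installs C7; the ketone is more electrophilic than the lactone carbonyl and C9 is quaternary, so no centre can epimerise.

Step 6
Reactants: 8 isopropenyl cyclopropane lactone; 9 carbon monoxide
Product: 10 cis-fused keto lactone (C6 ketone; C8=C9; lactone C11(=O)–O–C1)
Conditions: [Rh(CO)2Cl]2 (5 mol %), dppp (10 mol %), AgOTf (12 mol %), CO (1 atm), ClCH2CH2Cl, 80 °C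
Reagents that add atoms: none
Why: Cationic monovalent rhodium binds the isopropenyl π bond and adds oxidatively into the adjacent C5–C9 bond, giving a six-membered rhodacycle with an alkyl bond to C5 and an η3-allyl over C9–C8–C7; CO then inserts into the Rh–C5 bond and acyl–allyl reductive elimination at C7 forms C6–C7. The closest known reaction type is the rhodium-catalysed carbonylative (5+1) cycloaddition of vinylcyclopropanes to cyclohex-3-enones. Ring B closes by C–C reductive elimination from a seven-membered acyl rhodacycle, a metal-templated six-ring closure in which ring A and the lactone are spectators. No new stereocentre is formed: insertion of rhodium and of CO both proceed with retention at C5 and C10 is untouched, so the cis relation of H-5 and CH3-10 is carried over from the cyclopropane. The step needs cleavage of C5–C9 and not C9–C10; this is secured because C10 is quaternary and held in the lactone ring while C5 is the only proximal CH. The alkyl rhodium at C5 has no β-hydrogen (C4 and C10 are quaternary), which closes the diene-forming pathway, and elimination at C7 rather than C9 gives the six- and not the four-membered ring. The olefin ends at C8=C9, where it is tetrasubstituted and conjugated with the lactone carbonyl, so it has no drive to move toward the ketone.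

Step 7
Reactants: 10 cis-fused keto lactone
Product: 11 triol (C1 OH; C6 OH; C11 CH2OH; C8=C9)
Conditions: DIBAL-H (excess), CH2Cl2, −78 → 0 °C; Rochelle salt
Reagents that add atoms: none
Why: DIBAL-H reduces the ketone at −78 °C before the acidic C7 methylene can be enolised and then reduces the α,β-unsaturated lactone by 1,2-addition to the allylic 1,4-diol; C1 keeps its configuration.

Step 8
Reactants: 11 triol
Product: 12 C11 tert-butyldimethylsilyl ether of 11
Conditions: TBSCl (1.05 equiv), imidazole, CH2Cl2, 0 °C
Reagents that add atoms: tert-butyldimethylsilyl chloride, CC(C)(C)[Si](C)(C)Cl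
Why: Selective silylation of the primary allylic alcohol; both secondary alcohols are flanked by fully substituted or tertiary carbons.

Step 9
Reactants: 12 C11 tert-butyldimethylsilyl ether of 11
Product: 14 1,6-bis(S-methyl xanthate) of 12, via disodium bis-xanthate 13 (not isolated)
Conditions: CS2, NaH, imidazole (cat.), THF, 0 → 50 °C; then MeI
Reagents that add atoms: carbon disulfide, S=C=S; iodomethane, CI
Why: Xanthate formation, the first half of a Barton–McCombie deoxygenation; the small reagents reach hindered alkoxides, and CS2 is present before the base so that the alkoxides are trapped before a silyl group can migrate.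

Step 10
Reactants: 14 1,6-bis(S-methyl xanthate) of 12
Product: 15 tert-butyldimethylsilyl ether of [(4aR,8aS)-2,5,5,8a-tetramethyl-3,4,4a,5,6,7,8,8a-octahydronaphthalen-1-yl]methanol
Conditions: Bu3SnH, AIBN, PhSeSePh (20 mol %), toluene, 90 °C
Reagents that add atoms: none
Why: Barton–McCombie deoxygenation at C1 and C6; benzeneselenol formed from PhSeSePh and the stannane transfers hydrogen fast enough to quench the C1 radical before it can close onto C9 and undergo a 1,2-vinyl shift, while the C6 radical has no low-barrier rearrangement.

Step 11
Reactants: 15 silyl ether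
Product: 16 [(4aR,8aS)-2,5,5,8a-tetramethyl-3,4,4a,5,6,7,8,8a-octahydronaphthalen-1-yl]methanol
Conditions: TBAF, THF, 0 °C → rt
Reagents that add atoms: none
Why: Fluoride cleavage of a primary silyl ether; nothing else in the molecule is sensitive.

Step 12
Reactants: 16 allylic alcohol
Product: 17 (4aR,8aS)-2,5,5,8a-tetramethyl-3,4,4a,5,6,7,8,8a-octahydronaphthalene-1-carbaldehyde
Conditions: MnO2, CH2Cl2, rt
Reagents that add atoms: none
Why: MnO2 oxidation of an allylic alcohol to the enal; the neutral conditions leave the tetrasubstituted olefin in place.

Step 13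
Reactants: 17 enal
Product: 18 (4aR,8aS)-1-ethenyl-2,5,5,8a-tetramethyl-3,4,4a,5,6,7,8,8a-octahydronaphthalene
Conditions: Ph3PCH3Br, KOtBu, THF, 0 °C → rt
Reagents that add atoms: methyltriphenylphosphonium bromide, C[P+](c1ccccc1)(c1ccccc1)c1ccccc1.[Br-]
Why: Wittig methylenation installs C12; hindered tetrasubstituted enals of this type are known to react with the unhindered ylide.

Step 14
Reactants: 19 but-2-yne-1,4-diol
Product: 20 4-(tert-butyldimethylsilyloxy)but-2-yn-1-ol
Conditions: NaH (1.0 equiv), THF, 0 °C; TBSCl (1.0 equiv)
Reagents that add atoms: tert-butyldimethylsilyl chloride, CC(C)(C)[Si](C)(C)Cl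
Why: Monosilylation of a symmetrical diol through its sparingly soluble monosodium alkoxide.

Step 15
Reactants: 20 4-(tert-butyldimethylsilyloxy)but-2-yn-1-ol
Product: 22 (Z)-4-(tert-butyldimethylsilyloxy)-3-iodobut-2-en-1-ol, via cyclic alkenylalanate 21 (not isolated)
Conditions: Red-Al, THF, 0 °C; EtOAc; I2, −78 → 0 °C
Reagents that add atoms: iodine, II
Why: Alkoxide-directed trans-hydroalumination puts hydride on the carbon next to the carbinol (future C14) and aluminium on the distal carbon (future C13) in a five-membered alanate; iodinolysis with retention leaves iodine cis to CH2OH, which fixes the later C13=C14 geometry.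

Step 16
Reactants: 18 diene; 22 (Z)-4-(tert-butyldimethylsilyloxy)-3-iodobut-2-en-1-ol
Product: 24 (E)-3-[(tert-butyldimethylsilyloxy)methyl]-5-[(4aR,8aS)-2,5,5,8a-tetramethyl-3,4,4a,5,6,7,8,8a-octahydronaphthalen-1-yl]pent-2-en-1-ol, via B-alkyl-9-BBN borane 23 (not isolated)
Conditions: 9-BBN, THF, 0 °C → rt; then 22, PdCl2(dppf) (5 mol %), AsPh3, aq K3PO4, DMF, rt
Reagents that add atoms: none
Why: 9-BBN adds only to the monosubstituted vinyl group, with boron on C12, and leaves the tetrasubstituted olefin alone; the B-alkyl Suzuki–Miyaura coupling forms C12–C13 with retention at the alkenyl iodide, so C12 ends cis to C15.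

Step 17
Reactants: 24 allylic alcohol
Product: 25 (E)-3-[(tert-butyldimethylsilyloxy)methyl]-5-[(4aR,8aS)-2,5,5,8a-tetramethyl-3,4,4a,5,6,7,8,8a-octahydronaphthalen-1-yl]pent-2-enal
Conditions: MnO2, CH2Cl2, rt
Reagents that add atoms: none
Why: MnO2 oxidises the only free allylic alcohol (C15); the neutral conditions should keep the C13=C14 geometry.

Step 18
Reactants: 26 4-(bromomethyl)furan-2(5H)-one
Product: 27 [(5-oxo-2,5-dihydrofuran-3-yl)methyl]triphenylphosphonium bromide
Conditions: PPh3, toluene, 60 °C
Reagents that add atoms: triphenylphosphine, c1ccc(cc1)P(c1ccccc1)c1ccccc1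
Why: SN2 quaternisation of a primary allylic bromide by the phosphine.

Step 19
Reactants: 25 enal; 27 phosphonium bromide
Product: 29 tert-butyldimethylsilyl ether of the target, via phosphonium ylide 28 (not isolated)
Conditions: 27, NaHMDS (0.95 equiv), THF, −78 °C; then 25, −78 → 0 °C
Reagents that add atoms: none
Why: Wittig olefination forms C15=C16; the ylide is stabilised through the butenolide carbonyl, so the E olefin should dominate, and it is too weakly basic to deprotonate the γ-positions of the enal.

Step 20
Reactants: 29 tert-butyldimethylsilyl ether of the target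
Product: 30 4-[(1E,3E)-4-(hydroxymethyl)-6-[(4aR,8aS)-2,5,5,8a-tetramethyl-3,4,4a,5,6,7,8,8a-octahydronaphthalen-1-yl]hexa-1,3-dien-1-yl]furan-2(5H)-one
Conditions: HF·pyridine, pyridine, THF, 0 °C
Reagents that add atoms: none
Why: Buffered fluoride cleaves the primary silyl ether without base, so the butenolide and the triene are not exposed to conditions that could isomerise them.

## Compound list

1 | 2,4,4-trimethylcyclohex-2-en-1-one | CC1=CC(C)(C)CCC1=O | starting material
2 | (S)-2,4,4-trimethylcyclohex-2-en-1-ol | O[C@H]1CCC(C)(C)C=C1C | intermediate
3 | 2,2,6-trimethyl-4H-1,3-dioxin-4-one | CC1=CC(=O)OC(C)(C)O1 | starting material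
4 | acetylketene (3-oxobut-1-en-1-one) | CC(=O)C=C=O | intermediate (not isolated)
5 | (S)-2,4,4-trimethylcyclohex-2-en-1-yl 3-oxobutanoate | CC(=O)CC(=O)O[C@H]1CCC(C)(C)C=C1C | intermediate
6 | (S)-2,4,4-trimethylcyclohex-2-en-1-yl 2-diazo-3-oxobutanoate | CC(=O)C(=[N+]=[N-])C(=O)O[C@H]1CCC(C)(C)C=C1C | intermediate
7 | acetyl cyclopropane lactone: cyclopropane C5–C9–C10 fused to ring A, γ-lactone C9–C11(=O)–O–C1, acetyl on C9; C1 oxygen and C9 on the face opposite to C5–H and C10–CH3; C1 (S) | CC(=O)[C@@]12C(=O)O[C@H]3CCC(C)(C)[C@@H]1[C@@]23C | intermediate
8 | isopropenyl cyclopropane lactone: as 7 with C(CH3)=CH2 (C8, C7) on C9 | C=C(C)[C@@]12C(=O)O[C@H]3CCC(C)(C)[C@@H]1[C@@]23C | intermediate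
9 | carbon monoxide | [C-]#[O+] | starting material
10 | cis-fused keto lactone: C6 ketone, C8=C9, lactone C11(=O)–O–C1; C5–H and C10–CH3 cis, C1 oxygen on the opposite face | CC1=C2C(=O)O[C@H]3CCC(C)(C)[C@@H](C(=O)C1)[C@@]23C | intermediate
11 | triol: C1 OH (S), C6 OH (either epimer), C11 CH2OH, C8=C9, cis ring fusion | CC1=C(CO)[C@@]2(C)[C@@H](O)CCC(C)(C)[C@H]2C(O)C1 | intermediate
12 | C11 tert-butyldimethylsilyl ether of 11 | CC1=C(CO[Si](C)(C)C(C)(C)C)[C@@]2(C)[C@@H](O)CCC(C)(C)[C@H]2C(O)C1 | intermediate
13 | disodium 1,6-bis-xanthate of 12 | CC1=C(CO[Si](C)(C)C(C)(C)C)[C@@]2(C)[C@@H](OC(=S)[S-])CCC(C)(C)[C@H]2C(OC(=S)[S-])C1.[Na+].[Na+] | intermediate (not isolated)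
14 | 1,6-bis(S-methyl xanthate) of 12 | CC1=C(CO[Si](C)(C)C(C)(C)C)[C@@]2(C)[C@@H](OC(=S)SC)CCC(C)(C)[C@H]2C(OC(=S)SC)C1 | intermediate
15 | tert-butyldimethylsilyl ether of [(4aR,8aS)-2,5,5,8a-tetramethyl-3,4,4a,5,6,7,8,8a-octahydronaphthalen-1-yl]methanol | CC1=C(CO[Si](C)(C)C(C)(C)C)[C@@]2(C)CCCC(C)(C)[C@H]2CC1 | intermediate
16 | [(4aR,8aS)-2,5,5,8a-tetramethyl-3,4,4a,5,6,7,8,8a-octahydronaphthalen-1-yl]methanol | CC1=C(CO)[C@@]2(C)CCCC(C)(C)[C@H]2CC1 | intermediate
17 | (4aR,8aS)-2,5,5,8a-tetramethyl-3,4,4a,5,6,7,8,8a-octahydronaphthalene-1-carbaldehyde | CC1=C(C=O)[C@@]2(C)CCCC(C)(C)[C@H]2CC1 | intermediate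
18 | (4aR,8aS)-1-ethenyl-2,5,5,8a-tetramethyl-3,4,4a,5,6,7,8,8a-octahydronaphthalene | CC1=C(C=C)[C@@]2(C)CCCC(C)(C)[C@H]2CC1 | intermediate
19 | but-2-yne-1,4-diol | OCC#CCO | starting material
20 | 4-(tert-butyldimethylsilyloxy)but-2-yn-1-ol | OCC#CCO[Si](C)(C)C(C)(C)C | intermediate
21 | sodium cyclic alkenylalanate (1-oxa-2-aluminacyclopent-3-ene with two 2-methoxyethoxy groups on Al and CH2OTBS on the Al-bound carbon) | COCCO[Al-]1(OCCOC)OCC=C1CO[Si](C)(C)C(C)(C)C.[Na+] | intermediate (not isolated)
22 | (Z)-4-(tert-butyldimethylsilyloxy)-3-iodobut-2-en-1-ol | OC/C=C(\I)CO[Si](C)(C)C(C)(C)C | intermediate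
23 | 9-[2-[(4aR,8aS)-2,5,5,8a-tetramethyl-3,4,4a,5,6,7,8,8a-octahydronaphthalen-1-yl]ethyl]-9-borabicyclo[3.3.1]nonane | CC1=C(CCB3C4CCCC3CCC4)[C@@]2(C)CCCC(C)(C)[C@H]2CC1 | intermediate (not isolated)
24 | (E)-3-[(tert-butyldimethylsilyloxy)methyl]-5-[(4aR,8aS)-2,5,5,8a-tetramethyl-3,4,4a,5,6,7,8,8a-octahydronaphthalen-1-yl]pent-2-en-1-ol | CC1=C(CC/C(=C\CO)CO[Si](C)(C)C(C)(C)C)[C@@]2(C)CCCC(C)(C)[C@H]2CC1 | intermediate
25 | (E)-3-[(tert-butyldimethylsilyloxy)methyl]-5-[(4aR,8aS)-2,5,5,8a-tetramethyl-3,4,4a,5,6,7,8,8a-octahydronaphthalen-1-yl]pent-2-enal | CC1=C(CC/C(=C\C=O)CO[Si](C)(C)C(C)(C)C)[C@@]2(C)CCCC(C)(C)[C@H]2CC1 | intermediate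
26 | 4-(bromomethyl)furan-2(5H)-one | O=C1OCC(CBr)=C1 | starting material
27 | [(5-oxo-2,5-dihydrofuran-3-yl)methyl]triphenylphosphonium bromide | O=C1OCC(C[P+](c2ccccc2)(c2ccccc2)c2ccccc2)=C1.[Br-] | intermediate
28 | 4-[(triphenylphosphoranylidene)methyl]furan-2(5H)-one | O=C1OCC(C=P(c2ccccc2)(c2ccccc2)c2ccccc2)=C1 | intermediate (not isolated)
29 | 4-[(1E,3E)-4-[(tert-butyldimethylsilyloxy)methyl]-6-[(4aR,8aS)-2,5,5,8a-tetramethyl-3,4,4a,5,6,7,8,8a-octahydronaphthalen-1-yl]hexa-1,3-dien-1-yl]furan-2(5H)-one | CC1=C(CC/C(=C\C=C\C3=CC(=O)OC3)CO[Si](C)(C)C(C)(C)C)[C@@]2(C)CCCC(C)(C)[C@H]2CC1 | intermediate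
30 | 4-[(1E,3E)-4-(hydroxymethyl)-6-[(4aR,8aS)-2,5,5,8a-tetramethyl-3,4,4a,5,6,7,8,8a-octahydronaphthalen-1-yl]hexa-1,3-dien-1-yl]furan-2(5H)-one | CC1=C(CC/C(=C\C=C\C2=CC(=O)OC2)CO)[C@@]2(C)CCCC(C)(C)[C@H]2CC1 | target

## Step count and least certain steps

Total: 20 steps. Longest linear sequence: 17 steps (steps 1–13, 16, 17, 19, 20).

Step 6 (key step). Oxidative addition could be slow at this fully substituted, crowded cyclopropane, or could take the C9–C10 bond. The allyl intermediate could also lose a hydrogen from the C8 methyl and open to a diene, or eliminate at C9 to a four-membered ketone. If temperatures far above 100 °C were needed, a thermal homo-1,5-hydrogen shift between the cis C10 methyl and the isopropenyl group would begin to compete. Fallback, from 8: irradiation with Fe(CO)5 (zerovalent iron) in THF under CO is the stoichiometric version of the same bond reorganisation and is known to stop at an isolable σ-acyl π-allyl complex. That complex, the acyl π-allyl Fe(CO)3 ferracycle F1, would be isolated and made to eliminate reductively by heating under CO pressure. This returns to the route at 10.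

Step 10. The C1 radical might add to C9 and reopen (1,2-vinyl shift to a ring-expanded skeleton) faster than hydrogen transfer. Thioacylation of the neopentyl C1 alcohol in step 9 might also stay incomplete. Fallback, from 10, with no radical at C1:
- Ethane-1,2-dithiol and BF3·OEt2 give the C6 dithiolane F2, and Raney nickel in ethanol gives the C6-deoxy lactone F3.
- DIBAL-H gives the diol F4, and TBSCl/imidazole its C11 silyl ether F5.
- Dess–Martin periodinane gives the C1 ketone F6, which cannot conjugate because C10 is quaternary.
- Wolff–Kishner reduction (N2H4·H2O, KOH, diethylene glycol, 130 then 200 °C) removes the carbonyl, and the primary silyl ether is cleaved in the hot alkaline glycol.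

This returns to the route at 16.

Step 5. The basic ylide could deprotonate the acetyl methyl instead of adding, or addition could be slow at a carbonyl flanked by the quaternary C9 and the C10 methyl, leaving time for attack at the lactone. Fallback, from 2, which brings the isopropenyl group in with the carbenoid: esterification with 3-methylbut-3-enoic acid (EDC, DMAP) gives the 3-methylbut-3-enoate F7. Diazo transfer with p-ABSA and DBU gives the vinyldiazoacetate F8. Intramolecular cyclopropanation with Rh2(OAc)4 in CH2Cl2 at room temperature returns to the route at 8.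

Step 16. Transmetalation of the hindered homoallylic borane could be slow, so that protodeboronation or β-hydride elimination takes over, or the alkenyl iodide could lose its geometry on palladium. Fallback, from 18: hydroboration with 9-BBN and oxidation (NaOH, H2O2) give the primary alcohol F9, and I2/PPh3/imidazole the iodide F10. Zinc insertion (Zn, LiCl, THF) gives the alkylzinc iodide F11. Negishi coupling with 22 (PdCl2(dppf), THF, rt) tolerates the free hydroxyl and returns to the route at 24.

Step 19. E selectivity at C15=C16 could be eroded, the ylide could react through its ring γ-carbon, or reversible deprotonation of the enal could scramble C13=C14. Fallback, from 25, which forms C16–C17 instead of C15=C16: chromium-mediated boryl olefination of Takai type (CrCl2, LiI, Cl2CHBpin, THF) gives the (E)-dienyl pinacol boronate F12. Suzuki–Miyaura coupling with 4-bromofuran-2(5H)-one (PdCl2(dppf), K3PO4, THF/H2O) returns to the route at 29.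

## Further compounds

F1 | step 6 | acyl π-allyl Fe(CO)3 ferracycle from 8 (Fe bound to acyl C6 and to the C7–C8–C9 allyl unit; allyl written in its C7 σ form) | CC1=C2C(=O)O[C@H]3CCC(C)(C)[C@@H](C(=O)[Fe](=C=O)(=C=O)(=C=O)C1)[C@@]23C
F2 | step 10 | C6 1,3-dithiolane of 10 | CC1=C2C(=O)O[C@H]3CCC(C)(C)[C@@H](C4(SCCS4)C1)[C@@]23C
F3 | step 10 | C6-deoxy lactone (10 with CH2 at C6) | CC1=C2C(=O)O[C@H]3CCC(C)(C)[C@@H](CC1)[C@@]23C
F4 | step 10 | diol: C1 OH (S), C11 CH2OH, C8=C9, cis ring fusion | CC1=C(CO)[C@@]2(C)[C@@H](O)CCC(C)(C)[C@H]2CC1
F5 | step 10 | C11 tert-butyldimethylsilyl ether of F4 | CC1=C(CO[Si](C)(C)C(C)(C)C)[C@@]2(C)[C@@H](O)CCC(C)(C)[C@H]2CC1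
F6 | step 10 | C1 ketone of F5 | CC1=C(CO[Si](C)(C)C(C)(C)C)[C@@]2(C)C(=O)CCC(C)(C)[C@H]2CC1
F7 | step 5 | (S)-2,4,4-trimethylcyclohex-2-en-1-yl 3-methylbut-3-enoate | C=C(C)CC(=O)O[C@H]1CCC(C)(C)C=C1C
F8 | step 5 | (S)-2,4,4-trimethylcyclohex-2-en-1-yl 2-diazo-3-methylbut-3-enoate | C=C(C)C(=[N+]=[N-])C(=O)O[C@H]1CCC(C)(C)C=C1C
F9 | step 16 | 2-[(4aR,8aS)-2,5,5,8a-tetramethyl-3,4,4a,5,6,7,8,8a-octahydronaphthalen-1-yl]ethanol | CC1=C(CCO)[C@@]2(C)CCCC(C)(C)[C@H]2CC1
F10 | step 16 | (4aR,8aS)-1-(2-iodoethyl)-2,5,5,8a-tetramethyl-3,4,4a,5,6,7,8,8a-octahydronaphthalene | CC1=C(CCI)[C@@]2(C)CCCC(C)(C)[C@H]2CC1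
F11 | step 16 | alkylzinc iodide from F10 | CC1=C(CC[Zn]I)[C@@]2(C)CCCC(C)(C)[C@H]2CC1
F12 | step 19 | (1E,3E)-dienyl pinacol boronate from 25 (Bpin on C16) | CC1=C(CC/C(=C\C=C\B3OC(C)(C)C(C)(C)O3)CO[Si](C)(C)C(C)(C)C)[C@@]2(C)CCCC(C)(C)[C@H]2CC1
A1 | alternative 1 | cis-fused bicyclic β-keto ester, enol form (C8 enol, C11 methyl ester on C9, C3 hydroxyl syn to the C10 methyl) | OC1=C(C(=O)OC)[C@@]2(C)CC[C@H](O)C(C)(C)[C@H]2CC1
A2 | alternative 1 | methyl (6Z)-9-[(2S)-3,3-dimethyloxiran-2-yl]-7-methyl-3-oxonon-6-enoate | COC(=O)CC(=O)CC/C=C(C)\CC[C@@H]1OC1(C)C
A3 | alternative 2 | cis-5-[2-(tert-butyldimethylsilyloxy)ethyl]-1,1,4a,6-tetramethyl-3,4,4a,7,8,8a-hexahydronaphthalen-2(1H)-one | CC1=C(CCO[Si](C)(C)C(C)(C)C)[C@@]2(C)CCC(=O)C(C)(C)[C@H]2CC1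
A4 | alternative 2 | 6-[2-(tert-butyldimethylsilyloxy)ethyl]-1,3,3,5-tetramethyl-2-vinylbicyclo[2.2.2]oct-5-en-2-ol (vinyl syn to the C5=C6 bridge) | C=C[C@]1(O)C(C)(C)[C@H]2CC[C@]1(C)C(CCO[Si](C)(C)C(C)(C)C)=C2C
A5 | alternative 3 | cis-fused bicyclic diene with C8 tertiary carbinol, exocyclic C9=C11 carrying CH2OTBS, and C1=C2 | CC1(O)/C(=C\CO[Si](C)(C)C(C)(C)C)[C@@]2(C)C=CCC(C)(C)[C@H]2CC1
A6 | alternative 3 | 6-(tert-butyldimethylsilyloxy)-3-methyl-1-[(1R)-2,6,6-trimethylcyclohex-2-en-1-yl]hex-4-yn-3-ol (carbinol epimers) | CC1=CCCC(C)(C)[C@H]1CCC(C)(O)C#CCO[Si](C)(C)C(C)(C)C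
A7 | alternative 3 | (R)-α-ionone | CC1=CCCC(C)(C)[C@H]1/C=C/C(C)=O
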